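**Retrosynthetic overview**

- The strategy rests on ring C of the flavan unit (O1–C2–C3–C4–C4a–C8a). It is a reduced 2,4-diarylbenzopyrylium with all-trans C2 (aryl), C3 (OH) and C4, and C4 is bonded to C2' of the pyrogallol ring, the carbon wedged between C1' (which carries C2 of the flavonol) and C3'–O.
- Disconnections: flavonol pyranone ring (Algar–Flynn–Oyamada on a chalcone from aldehyde 20 and acetophenone 2); C2–H and C3–OH (hydroboration of 4H-chromene 16); C4–H (enantioselective hydride transfer to the flavylium ion from racemic carbinol 14); C4–C2' (aryllithium 13 plus flavone 6).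
- Ring order: pyranone of the lower unit (step 3), hindered aryl joined at C4 (step 9), ring C dearomatized (step 10) and saturated (step 11), flavonol pyranone ring closed last (step 15), then global debenzylation.

Key step: step 10

Assumption: the sense of induction of the chiral phosphoric acid cannot be predicted with certainty for a 4-aryl group with two ortho substituents. The acid enantiomer that gives (4S)-16 is used; a pilot run settles the choice.

**Step 1**
Reactants: 1 2,4-dihydroxyacetophenone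
Product: 2 4-benzyloxy-2-hydroxyacetophenone
Conditions: BnBr (1.05 equiv), K2CO3, acetone, reflux
Reagents that add atoms: benzyl bromide BrCc1ccccc1
Why: The 2-hydroxyl is held in a hydrogen bond to the acetyl carbonyl and is the poorer nucleophile, so Williamson etherification with one equivalent of benzyl bromide should occur at the 4-hydroxyl only.

**Step 2**
Reactants: 2 4-benzyloxy-2-hydroxyacetophenone; 3 3,4-dibenzyloxybenzaldehyde
Product: 4 (E)-1-(4-benzyloxy-2-hydroxyphenyl)-3-(3,4-dibenzyloxyphenyl)prop-2-en-1-one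
Conditions: KOH (50% aq.), EtOH/THF, rt
Reagents that add atoms: none
Why: Claisen–Schmidt condensation of the methyl ketone enolate with the non-enolizable aldehyde, followed by E1cB loss of water, should give the (E)-chalcone.

**Step 3**
Reactants: 4 (E)-1-(4-benzyloxy-2-hydroxyphenyl)-3-(3,4-dibenzyloxyphenyl)prop-2-en-1-one
Product: 6 7-benzyloxy-2-(3,4-dibenzyloxyphenyl)chromen-4-one, via racemic flavanone 5 (not isolated)
Conditions: I2 (10 mol%), DMSO, 130 °C
Reagents that add atoms: none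
Why: In this I2/DMSO oxidative cyclization, oxa-Michael closure of the 2'-phenol gives the flavanone, which is iodinated next to the carbonyl and loses HI to give the flavone, while DMSO reoxidizes HI to I2.

**Step 4**
Reactants: 7 methyl gallate
Product: 8 methyl 3,4,5-tribenzyloxybenzoate
Conditions: BnBr (3.5 equiv), K2CO3, DMF, 60 °C
Reagents that add atoms: benzyl bromide BrCc1ccccc1
Why: Exhaustive Williamson etherification of the three phenols should proceed cleanly because the ester is inert to carbonate.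

**Step 5**
Reactants: 8 methyl 3,4,5-tribenzyloxybenzoate
Product: 9 3,4,5-tribenzyloxybenzyl alcohol
Conditions: LiAlH4, THF, 0 °C → rt; then H2O
Reagents that add atoms: none
Why: Hydride reduction of the ester with LiAlH4 should give the benzylic alcohol without touching the benzyl ethers.

**Step 6**
Reactants: 9 3,4,5-tribenzyloxybenzyl alcohol
Product: 10 2-bromo-3,4,5-tribenzyloxybenzyl alcohol
Conditions: NBS (1.05 equiv), CH2Cl2, 0 °C → rt, dark
Reagents that add atoms: N-bromosuccinimide O=C1CCC(=O)N1Br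
Why: Electrophilic aromatic bromination can only occur at the two equivalent free ring positions (ortho to the CH2OH carbon, ortho and para to alkoxy groups), so one equivalent of NBS should give the single monobromide.

**Step 7**
Reactants: 10 2-bromo-3,4,5-tribenzyloxybenzyl alcohol
Product: 11 2-bromo-3,4,5-tribenzyloxybenzaldehyde
Conditions: MnO2 (activated, excess), CH2Cl2, rt
Reagents that add atoms: none
Why: Oxidation of the electron-rich benzylic alcohol with MnO2 should stop at the aldehyde.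

**Step 8**
Reactants: 11 2-bromo-3,4,5-tribenzyloxybenzaldehyde
Product: 12 2-(2-bromo-3,4,5-tribenzyloxyphenyl)-1,3-dioxolane
Conditions: HOCH2CH2OH, p-TsOH·H2O (cat.), toluene, reflux, Dean–Stark
Reagents that add atoms: ethylene glycol OCCO
Why: Acid-catalysed acetalization with azeotropic removal of water masks the aldehyde against the organolithium chemistry of the next step.

**Step 9**
Reactants: 12 2-(2-bromo-3,4,5-tribenzyloxyphenyl)-1,3-dioxolane; 6 7-benzyloxy-2-(3,4-dibenzyloxyphenyl)chromen-4-one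
Product: 14 racemic 7-benzyloxy-2-(3,4-dibenzyloxyphenyl)-4-[2,3,4-tris(benzyloxy)-6-(1,3-dioxolan-2-yl)phenyl]-4H-chromen-4-ol, via aryllithium 13 (not isolated)
Conditions: n-BuLi (1.0 equiv on 12), THF, −78 °C; then 6 in THF, −78 → −20 °C; H2O quench; Et3N-deactivated silica
Reagents that add atoms: none
Why: Bromine–lithium exchange is fast at −78 °C, and the acetal-chelated aryllithium, a hard nucleophile, should add 1,2 to the flavone carbonyl to forge the C4–C2' bond and give the tertiary carbinol (flavylium pseudo-base), whose configuration is irrelevant because it is erased in step 10.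

**Step 10**
Reactants: 14 racemic 7-benzyloxy-2-(3,4-dibenzyloxyphenyl)-4-[2,3,4-tris(benzyloxy)-6-(1,3-dioxolan-2-yl)phenyl]-4H-chromen-4-ol
Product: 16 (4S)-7-benzyloxy-2-(3,4-dibenzyloxyphenyl)-4-[2,3,4-tris(benzyloxy)-6-(1,3-dioxolan-2-yl)phenyl]-4H-chromene, via flavylium phosphate ion pair 15 (not isolated)
Conditions: TRIP [3,3'-bis(2,4,6-triisopropylphenyl)-1,1'-binaphthyl-2,2'-diyl hydrogen phosphate] (10 mol%, the enantiomer that furnishes (4S)-16), diethyl 2,6-dimethyl-1,4-dihydropyridine-3,5-dicarboxylate (Hantzsch ester, 1.3 equiv), 5 Å MS, toluene, −20 °C → rt, Ar; product used directly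
Reagents that add atoms: none
Why: The chiral phosphoric acid protonates the tertiary hydroxyl of 14, water leaves, and the 7-benzyloxy-stabilized 4-arylflavylium cation is held as a contact ion pair 15 with the chiral phosphate, which also hydrogen-bonds the N–H of the Hantzsch ester so that hydride is passed to C4 on one enantiotopic face. The closest known reaction type is the chiral phosphoric acid catalysed ion-pair transfer hydrogenation of 2,4-diarylbenzopyrylium ions generated from chromenols, which gives 4-aryl-4H-chromenes; the second ortho substituent on the 4-aryl group is the only extension. No ring is closed: the aromatic pyrylium ring C is dearomatized and the C4–H bond is the only bond formed. The C4 stereocentre is controlled by the phosphate counter-anion alone, since the racemic carbinol centre is destroyed on ionization, and both rotamers about the C4–aryl bond lead to the same C4 configuration once the sp3 centre allows rotation. The step needs attack at C4 and not at C2, which is expected because the 3,4-dibenzyloxyphenyl group conjugates with and deactivates C2, whereas the twisted 4-aryl group leaves C4 the most electron-poor position and attack there keeps the 2-aryl enol ether conjugated; the sieves take up the liberated water so that the dioxolane is not hydrolysed.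

**Step 11**
Reactants: 16 (4S)-7-benzyloxy-2-(3,4-dibenzyloxyphenyl)-4-[2,3,4-tris(benzyloxy)-6-(1,3-dioxolan-2-yl)phenyl]-4H-chromene
Product: 18 (2R,3S,4S)-7-benzyloxy-2-(3,4-dibenzyloxyphenyl)-4-[2,3,4-tris(benzyloxy)-6-(1,3-dioxolan-2-yl)phenyl]chroman-3-ol, via C3 alkylborane 17 (not isolated)
Conditions: BH3·THF, THF, 0 °C → rt; then aq. NaOH, 30% H2O2, 0 °C
Reagents that add atoms: hydrogen peroxide OO
Why: Hydroboration–oxidation of the enol ether adds B–H syn through a four-centre transition state, with boron on C3 (beta to the ring oxygen, remote from the C2 aryl) and on the face opposite the bulky C4 aryl, and oxidation of the C–B bond with retention should give the 3-hydroxyl trans to the C4 aryl and the C2 aryl trans to the 3-hydroxyl.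

**Step 12**
Reactants: 18 (2R,3S,4S)-7-benzyloxy-2-(3,4-dibenzyloxyphenyl)-4-[2,3,4-tris(benzyloxy)-6-(1,3-dioxolan-2-yl)phenyl]chroman-3-ol
Product: 19 (2R,3S,4S)-3,7-bis(benzyloxy)-2-(3,4-dibenzyloxyphenyl)-4-[2,3,4-tris(benzyloxy)-6-(1,3-dioxolan-2-yl)phenyl]chromane
Conditions: NaH, BnBr, n-Bu4NI (cat.), DMF, 0 °C → rt
Reagents that add atoms: benzyl bromide BrCc1ccccc1
Why: Williamson benzylation of the secondary alkoxide caps the 3-hydroxyl so that it cannot form a six-membered lactol with the aldehyde released in the next step, and the C4–H is not acidic enough to be removed by NaH.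

**Step 13**
Reactants: 19 (2R,3S,4S)-3,7-bis(benzyloxy)-2-(3,4-dibenzyloxyphenyl)-4-[2,3,4-tris(benzyloxy)-6-(1,3-dioxolan-2-yl)phenyl]chromane
Product: 20 3,4,5-tris(benzyloxy)-2-[(2R,3S,4S)-3,7-bis(benzyloxy)-2-(3,4-dibenzyloxyphenyl)chroman-4-yl]benzaldehyde
Conditions: 1 M HCl, THF, rt
Reagents that add atoms: water O
Why: Acid-catalysed hydrolysis of the electron-rich aryl dioxolane should release the aldehyde under conditions that leave the benzyl ethers and the 5-deoxy 4-arylflavan untouched.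

**Step 14**
Reactants: 20 3,4,5-tris(benzyloxy)-2-[(2R,3S,4S)-3,7-bis(benzyloxy)-2-(3,4-dibenzyloxyphenyl)chroman-4-yl]benzaldehyde; 2 4-benzyloxy-2-hydroxyacetophenone
Product: 21 (E)-1-(4-benzyloxy-2-hydroxyphenyl)-3-{3,4,5-tris(benzyloxy)-2-[(2R,3S,4S)-3,7-bis(benzyloxy)-2-(3,4-dibenzyloxyphenyl)chroman-4-yl]phenyl}prop-2-en-1-one
Conditions: KOH (50% aq.), EtOH/1,4-dioxane, rt → 40 °C
Reagents that add atoms: none
Why: Claisen–Schmidt condensation of the enolate of 2 with the non-enolizable aldehyde should give the (E)-chalcone, and the fully etherified flavan has no free phenol through which base could open ring C or epimerize C2.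

**Step 15**
Reactants: 21 (E)-1-(4-benzyloxy-2-hydroxyphenyl)-3-{3,4,5-tris(benzyloxy)-2-[(2R,3S,4S)-3,7-bis(benzyloxy)-2-(3,4-dibenzyloxyphenyl)chroman-4-yl]phenyl}prop-2-en-1-one
Product: 23 7-benzyloxy-3-hydroxy-2-{3,4,5-tris(benzyloxy)-2-[(2R,3S,4S)-3,7-bis(benzyloxy)-2-(3,4-dibenzyloxyphenyl)chroman-4-yl]phenyl}chromen-4-one, via dihydroflavonol 22 (not isolated)
Conditions: 30% H2O2, aq. NaOH, MeOH/THF, 0 °C → rt
Reagents that add atoms: hydrogen peroxide OO
Why: In the Algar–Flynn–Oyamada reaction the phenoxide closes onto the beta-carbon of the peroxide-activated enone to give the 3-hydroxyflavanone, which alkaline peroxide dehydrogenates to the flavonol, and the absence of a 6'-substituent on the acetophenone ring disfavours the aurone pathway.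

**Step 16**
Reactants: 23 7-benzyloxy-3-hydroxy-2-{3,4,5-tris(benzyloxy)-2-[(2R,3S,4S)-3,7-bis(benzyloxy)-2-(3,4-dibenzyloxyphenyl)chroman-4-yl]phenyl}chromen-4-one
Product: 24 3,7-dihydroxy-2-{3,4,5-trihydroxy-2-[(2R,3S,4S)-3,7-dihydroxy-2-(3,4-dihydroxyphenyl)chroman-4-yl]phenyl}chromen-4-one (CNP0381334.2)
Conditions: H2 (1 atm), Pd(OH)2/C, THF/MeOH, rt; filtration and concentration under Ar
Reagents that add atoms: none
Why: Catalytic hydrogenolysis should cleave the eight O-benzyl ethers faster than the cyclic C2–O1 ether or the chromone double bond, and it touches none of the three stereocentres.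

**Compound list**

1 | 2,4-dihydroxyacetophenone | CC(=O)c1ccc(O)cc1O | starting material
2 | 4-benzyloxy-2-hydroxyacetophenone | CC(=O)c1ccc(OCc2ccccc2)cc1O | intermediate
3 | 3,4-dibenzyloxybenzaldehyde | O=Cc1ccc(OCc2ccccc2)c(OCc2ccccc2)c1 | starting material
4 | (E)-1-(4-benzyloxy-2-hydroxyphenyl)-3-(3,4-dibenzyloxyphenyl)prop-2-en-1-one | O=C(/C=C/c1ccc(OCc2ccccc2)c(OCc2ccccc2)c1)c1ccc(OCc2ccccc2)cc1O | intermediate
5 | racemic 7-benzyloxy-2-(3,4-dibenzyloxyphenyl)chroman-4-one (flavanone) | O=C1CC(c2ccc(OCc3ccccc3)c(OCc3ccccc3)c2)Oc2cc(OCc3ccccc3)ccc12 | intermediate (not isolated)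
6 | 7-benzyloxy-2-(3,4-dibenzyloxyphenyl)chromen-4-one (flavone) | O=c1cc(-c2ccc(OCc3ccccc3)c(OCc3ccccc3)c2)oc2cc(OCc3ccccc3)ccc12 | intermediate
7 | methyl gallate | COC(=O)c1cc(O)c(O)c(O)c1 | starting material
8 | methyl 3,4,5-tribenzyloxybenzoate | COC(=O)c1cc(OCc2ccccc2)c(OCc2ccccc2)c(OCc2ccccc2)c1 | intermediate
9 | 3,4,5-tribenzyloxybenzyl alcohol | OCc1cc(OCc2ccccc2)c(OCc2ccccc2)c(OCc2ccccc2)c1 | intermediate
10 | 2-bromo-3,4,5-tribenzyloxybenzyl alcohol | OCc1cc(OCc2ccccc2)c(OCc2ccccc2)c(OCc2ccccc2)c1Br | intermediate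
11 | 2-bromo-3,4,5-tribenzyloxybenzaldehyde | O=Cc1cc(OCc2ccccc2)c(OCc2ccccc2)c(OCc2ccccc2)c1Br | intermediate
12 | 2-(2-bromo-3,4,5-tribenzyloxyphenyl)-1,3-dioxolane | Brc1c(C2OCCO2)cc(OCc2ccccc2)c(OCc2ccccc2)c1OCc1ccccc1 | intermediate
13 | [2,3,4-tris(benzyloxy)-6-(1,3-dioxolan-2-yl)phenyl]lithium | [Li]c1c(C2OCCO2)cc(OCc2ccccc2)c(OCc2ccccc2)c1OCc1ccccc1 | intermediate (not isolated)
14 | racemic 7-benzyloxy-2-(3,4-dibenzyloxyphenyl)-4-[2,3,4-tris(benzyloxy)-6-(1,3-dioxolan-2-yl)phenyl]-4H-chromen-4-ol | OC1(c2c(C3OCCO3)cc(OCc3ccccc3)c(OCc3ccccc3)c2OCc2ccccc2)C=C(c2ccc(OCc3ccccc3)c(OCc3ccccc3)c2)Oc2cc(OCc3ccccc3)ccc21 | intermediate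
15 | 7-benzyloxy-2-(3,4-dibenzyloxyphenyl)-4-[2,3,4-tris(benzyloxy)-6-(1,3-dioxolan-2-yl)phenyl]chromenylium (cation shown; counter-ion is the chiral phosphate of the catalyst) | C1COC(O1)c1cc(OCc2ccccc2)c(OCc2ccccc2)c(OCc2ccccc2)c1-c1cc(-c2ccc(OCc3ccccc3)c(OCc3ccccc3)c2)[o+]c2cc(OCc3ccccc3)ccc12 | intermediate (not isolated)
16 | (4S)-7-benzyloxy-2-(3,4-dibenzyloxyphenyl)-4-[2,3,4-tris(benzyloxy)-6-(1,3-dioxolan-2-yl)phenyl]-4H-chromene | C1COC(O1)c1cc(OCc2ccccc2)c(OCc2ccccc2)c(OCc2ccccc2)c1[C@@H]1c2ccc(OCc3ccccc3)cc2OC(c2ccc(OCc3ccccc3)c(OCc3ccccc3)c2)=C1 | intermediate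
17 | C3 alkylborane of 16 (BH2 on C3, trans to both aryl groups; configuration as in 18) | C1COC(O1)c1cc(OCc2ccccc2)c(OCc2ccccc2)c(OCc2ccccc2)c1[C@@H]1c2ccc(OCc3ccccc3)cc2O[C@H](c2ccc(OCc3ccccc3)c(OCc3ccccc3)c2)[C@H]1B | intermediate (not isolated)
18 | (2R,3S,4S)-7-benzyloxy-2-(3,4-dibenzyloxyphenyl)-4-[2,3,4-tris(benzyloxy)-6-(1,3-dioxolan-2-yl)phenyl]chroman-3-ol (all-trans) | C1COC(O1)c1cc(OCc2ccccc2)c(OCc2ccccc2)c(OCc2ccccc2)c1[C@@H]1c2ccc(OCc3ccccc3)cc2O[C@H](c2ccc(OCc3ccccc3)c(OCc3ccccc3)c2)[C@H]1O | intermediate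
19 | (2R,3S,4S)-3,7-bis(benzyloxy)-2-(3,4-dibenzyloxyphenyl)-4-[2,3,4-tris(benzyloxy)-6-(1,3-dioxolan-2-yl)phenyl]chromane | C1COC(O1)c1cc(OCc2ccccc2)c(OCc2ccccc2)c(OCc2ccccc2)c1[C@@H]1c2ccc(OCc3ccccc3)cc2O[C@H](c2ccc(OCc3ccccc3)c(OCc3ccccc3)c2)[C@H]1OCc1ccccc1 | intermediate
20 | 3,4,5-tris(benzyloxy)-2-[(2R,3S,4S)-3,7-bis(benzyloxy)-2-(3,4-dibenzyloxyphenyl)chroman-4-yl]benzaldehyde | O=Cc1cc(OCc2ccccc2)c(OCc2ccccc2)c(OCc2ccccc2)c1[C@@H]1c2ccc(OCc3ccccc3)cc2O[C@H](c2ccc(OCc3ccccc3)c(OCc3ccccc3)c2)[C@H]1OCc1ccccc1 | intermediate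
21 | (E)-1-(4-benzyloxy-2-hydroxyphenyl)-3-{3,4,5-tris(benzyloxy)-2-[(2R,3S,4S)-3,7-bis(benzyloxy)-2-(3,4-dibenzyloxyphenyl)chroman-4-yl]phenyl}prop-2-en-1-one | O=C(/C=C/c1cc(OCc2ccccc2)c(OCc2ccccc2)c(OCc2ccccc2)c1[C@@H]1c2ccc(OCc3ccccc3)cc2O[C@H](c2ccc(OCc3ccccc3)c(OCc3ccccc3)c2)[C@H]1OCc1ccccc1)c1ccc(OCc2ccccc2)cc1O | intermediate
22 | 7-benzyloxy-3-hydroxy-2-{3,4,5-tris(benzyloxy)-2-[(2R,3S,4S)-3,7-bis(benzyloxy)-2-(3,4-dibenzyloxyphenyl)chroman-4-yl]phenyl}chroman-4-one (dihydroflavonol; mixture at the new C2 and C3) | O=C1C(O)C(c2cc(OCc3ccccc3)c(OCc3ccccc3)c(OCc3ccccc3)c2[C@@H]2c3ccc(OCc4ccccc4)cc3O[C@H](c3ccc(OCc4ccccc4)c(OCc4ccccc4)c3)[C@H]2OCc2ccccc2)Oc2cc(OCc3ccccc3)ccc12 | intermediate (not isolated)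
23 | 7-benzyloxy-3-hydroxy-2-{3,4,5-tris(benzyloxy)-2-[(2R,3S,4S)-3,7-bis(benzyloxy)-2-(3,4-dibenzyloxyphenyl)chroman-4-yl]phenyl}chromen-4-one (octabenzyl ether of the target) | O=c1c(O)c(-c2cc(OCc3ccccc3)c(OCc3ccccc3)c(OCc3ccccc3)c2[C@@H]2c3ccc(OCc4ccccc4)cc3O[C@H](c3ccc(OCc4ccccc4)c(OCc4ccccc4)c3)[C@H]2OCc2ccccc2)oc2cc(OCc3ccccc3)ccc12 | intermediate
24 | 3,7-dihydroxy-2-{3,4,5-trihydroxy-2-[(2R,3S,4S)-3,7-dihydroxy-2-(3,4-dihydroxyphenyl)chroman-4-yl]phenyl}chromen-4-one (CNP0381334.2) | O=c1c(O)c(-c2cc(O)c(O)c(O)c2[C@@H]2c3ccc(O)cc3O[C@H](c3ccc(O)c(O)c3)[C@H]2O)oc2cc(O)ccc12 | target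

**Totals**

Total step count: 16. Longest linear sequence: 13 steps (7 to 24, steps 4 to 16).

**Steps most likely to fail**

1. Step 10. Hydride transfer to C4 may be slow because the perpendicular 4-aryl group, with a substituent at each ortho position, shields both faces of C4. Hydride may then leak to C2, or the phosphate may discriminate the two faces poorly; the water set free may also hydrolyse the dioxolane. The fallback replaces catalytic induction by resolution; it sets out from 14 and returns at 18.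
   - 14 would be reduced without induction (diphenyl phosphate 10 mol%, Hantzsch ester, CH2Cl2, rt) to the racemic 4H-chromene F1, possibly accompanied by the racemic 2H-chromene regioisomer F2 from attack at C2.
   - The mixture need not be separated: syn hydroboration of the C3=C4 bond of F2 anti to its C2 aryl group (boron again on C3) leads to the same all-trans relative configuration as hydroboration of F1.
   - BH3·THF followed by NaOH/H2O2 should therefore give the racemic all-trans alcohol F3.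
   - Acylation with (1S)-camphanic chloride (Et3N, DMAP, CH2Cl2) would give the camphanate of the (2R,3S,4S)-alcohol F4 and the camphanate of the (2S,3R,4R)-alcohol F5, to be separated by chromatography or crystallization and assigned by X-ray analysis.
   - Saponification of F4 (LiOH, THF/MeOH/H2O, then mild acid) would return 18.

2. Step 9. The aryllithium with two ortho substituents may add only sluggishly to the vinylogous-ester carbonyl of 6, with conjugate addition at C2 or metalation at benzylic ether positions taking over on warming. The fallback makes the C4–C2' bond by cross-coupling instead of carbonyl addition; it sets out from 2 and 12 and returns at 16.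
   - 2 would be condensed with diethyl carbonate (NaH, toluene, reflux) to 7-benzyloxy-4-hydroxycoumarin F6, then converted with Tf2O/Et3N into the coumarin 4-triflate F7.
   - 12 would be lithiated (n-BuLi, −78 °C), borylated with B(OMe)3 and hydrolysed near neutral pH to the arylboronic acid F8.
   - Suzuki–Miyaura coupling of F7 and F8 (Pd(OAc)2, SPhos, K3PO4, toluene/H2O, 80 °C) should give the 4-arylcoumarin F9.
   - 3,4-Dibenzyloxyphenyllithium F10 (from commercial 4-bromo-1,2-bis(benzyloxy)benzene and n-BuLi) would add once to the lactone carbonyl at −78 °C to give the racemic 2,4-diaryl-2H-chromen-2-ol F11.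
   - F11 is the regioisomeric pseudo-base; under the conditions of step 10 it ionizes to the same ion pair 15 and is reduced to 16.

3. Step 15. The bulky flavanyl group ortho to the beta-carbon may retard the oxidative cyclization, so that the reaction stalls at the dihydroflavonol, diverts to aurone-type closure at the alpha-carbon, or the enone is cleaved by alkaline peroxide. The fallback separates ring closure from C3 hydroxylation; it sets out from 21 and returns at 23.
   - 21 would be cyclized with catalytic I2 in DMSO at 120 °C (as in step 3) to the flavone F12.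
   - The C2=C3 bond of F12 would be epoxidized with dimethyldioxirane (acetone/CH2Cl2, 0 °C) to the flavone 2,3-epoxide F13.
   - A trace of p-TsOH should open and tautomerize F13 to the flavonol 23.

**Further compounds**

F1 | step 10 | racemic 7-benzyloxy-2-(3,4-dibenzyloxyphenyl)-4-[2,3,4-tris(benzyloxy)-6-(1,3-dioxolan-2-yl)phenyl]-4H-chromene | C1COC(O1)c1cc(OCc2ccccc2)c(OCc2ccccc2)c(OCc2ccccc2)c1C1c2ccc(OCc3ccccc3)cc2OC(c2ccc(OCc3ccccc3)c(OCc3ccccc3)c2)=C1
F2 | step 10 | racemic 7-benzyloxy-2-(3,4-dibenzyloxyphenyl)-4-[2,3,4-tris(benzyloxy)-6-(1,3-dioxolan-2-yl)phenyl]-2H-chromene | C1COC(O1)c1cc(OCc2ccccc2)c(OCc2ccccc2)c(OCc2ccccc2)c1C1=CC(c2ccc(OCc3ccccc3)c(OCc3ccccc3)c2)Oc2cc(OCc3ccccc3)ccc12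
F3 | step 10 | racemic all-trans 7-benzyloxy-2-(3,4-dibenzyloxyphenyl)-4-[2,3,4-tris(benzyloxy)-6-(1,3-dioxolan-2-yl)phenyl]chroman-3-ol (racemate; one enantiomer drawn) | C1COC(O1)c1cc(OCc2ccccc2)c(OCc2ccccc2)c(OCc2ccccc2)c1[C@@H]1c2ccc(OCc3ccccc3)cc2O[C@H](c2ccc(OCc3ccccc3)c(OCc3ccccc3)c2)[C@H]1O
F4 | step 10 | (1S,4R)-camphanate ester of the (2R,3S,4S)-alcohol 18 | C1COC(O1)c1cc(OCc2ccccc2)c(OCc2ccccc2)c(OCc2ccccc2)c1[C@@H]1c2ccc(OCc3ccccc3)cc2O[C@H](c2ccc(OCc3ccccc3)c(OCc3ccccc3)c2)[C@H]1OC(=O)[C@@]12CC[C@@](C)(C(=O)O1)C2(C)C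
F5 | step 10 | (1S,4R)-camphanate ester of the (2S,3R,4R)-alcohol | C1COC(O1)c1cc(OCc2ccccc2)c(OCc2ccccc2)c(OCc2ccccc2)c1[C@H]1c2ccc(OCc3ccccc3)cc2O[C@@H](c2ccc(OCc3ccccc3)c(OCc3ccccc3)c2)[C@@H]1OC(=O)[C@@]12CC[C@@](C)(C(=O)O1)C2(C)C
F6 | step 9 | 7-benzyloxy-4-hydroxycoumarin | O=c1cc(O)c2ccc(OCc3ccccc3)cc2o1
F7 | step 9 | 7-benzyloxy-2-oxo-2H-chromen-4-yl trifluoromethanesulfonate | O=c1cc(OS(=O)(=O)C(F)(F)F)c2ccc(OCc3ccccc3)cc2o1
F8 | step 9 | [2,3,4-tris(benzyloxy)-6-(1,3-dioxolan-2-yl)phenyl]boronic acid | OB(O)c1c(C2OCCO2)cc(OCc2ccccc2)c(OCc2ccccc2)c1OCc1ccccc1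
F9 | step 9 | 7-benzyloxy-4-[2,3,4-tris(benzyloxy)-6-(1,3-dioxolan-2-yl)phenyl]coumarin | O=c1cc(-c2c(C3OCCO3)cc(OCc3ccccc3)c(OCc3ccccc3)c2OCc2ccccc2)c2ccc(OCc3ccccc3)cc2o1
F10 | step 9 | (3,4-dibenzyloxyphenyl)lithium | [Li]c1ccc(OCc2ccccc2)c(OCc2ccccc2)c1
F11 | step 9 | racemic 7-benzyloxy-2-(3,4-dibenzyloxyphenyl)-4-[2,3,4-tris(benzyloxy)-6-(1,3-dioxolan-2-yl)phenyl]-2H-chromen-2-ol | OC1(c2ccc(OCc3ccccc3)c(OCc3ccccc3)c2)C=C(c2c(C3OCCO3)cc(OCc3ccccc3)c(OCc3ccccc3)c2OCc2ccccc2)c2ccc(OCc3ccccc3)cc2O1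
F12 | step 15 | 7-benzyloxy-2-{3,4,5-tris(benzyloxy)-2-[(2R,3S,4S)-3,7-bis(benzyloxy)-2-(3,4-dibenzyloxyphenyl)chroman-4-yl]phenyl}chromen-4-one | O=c1cc(-c2cc(OCc3ccccc3)c(OCc3ccccc3)c(OCc3ccccc3)c2[C@@H]2c3ccc(OCc4ccccc4)cc3O[C@H](c3ccc(OCc4ccccc4)c(OCc4ccccc4)c3)[C@H]2OCc2ccccc2)oc2cc(OCc3ccccc3)ccc12
F13 | step 15 | 2,3-epoxide of flavone F12 (mixture at the epoxide carbons) | O=C1C2OC2(c2cc(OCc3ccccc3)c(OCc3ccccc3)c(OCc3ccccc3)c2[C@@H]2c3ccc(OCc4ccccc4)cc3O[C@H](c3ccc(OCc4ccccc4)c(OCc4ccccc4)c3)[C@H]2OCc2ccccc2)Oc2cc(OCc3ccccc3)ccc12
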